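A reading at 30 h comes later than any reading of Saturday's or Friday's run, yet Saturday's left-handed product read 28.3% at 10.0 h and 29.6% at 25.0 h, so the choice for the next flask concerns its catalyst charge more than its length.

the same everywhere: left-handed substrate 0.050 M; right-handed substrate 0.050 M; gas 4.5 mM (held)

| charge | free catalyst | remark | time |
|---|---|---|---|
| Saturday's | 0.1 mol% | run made earlier |  |
| Friday's | 0.4 mol% | run made earlier |  |
| flask | 0.2 mol% |  | 30 h |

| run | time / h | left-handed product / % | right-handed product / % |
|---|---|---|---|
| Saturday's | 1.33 | 14.8 | 0 |
| Saturday's | 4.00 | 24.6 | 0 |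
| Saturday's | 6.00 | 26.1 | 1.0 |
| Saturday's | 10.0 | 28.3 | 0 |
| Saturday's | 15.0 | 26.7 | 0 |
| Saturday's | 20.0 | 27.5 | 0.5 |
| Saturday's | 25.0 | 29.6 | 0 |
| Friday's | 2.00 | 27.0 | 0 |
| Friday's | 3.00 | 32.5 | 0 |
| Friday's | 4.00 | 32.4 | 0 |
| Friday's | 6.00 | 33.9 | 3.2 |
| Friday's | 10.0 | 35.6 | 0.4 |
| Friday's | 15.0 | 36.1 | 0.1 |
| Friday's | 25.0 | 36.9 | 0.8 |

(readings scatter by 1 percentage point)

- free catalyst is single-handed; left-handed substrate and right-handed substrate are mirror images of each other, charged as a racemate, each of them at the stated concentration
- at the start none of the gas is in solution
- an excess is below zero if the other one leads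

* excess of left-handed product over right-handed product in the product at 3.0 h
* excess of left-handed product over right-handed product in the product at 30 h
* part of the left-handed substrate and right-handed substrate charged together that has reacted at 30 h

Let the exposure E be the natural logarithm of one over the fraction of left-handed substrate left. Averaged from 10.0 h on, Saturday's run gives E = 0.822 and Friday's gives 1.29. By that reading Friday's run still holds 27.5% of its left-handed substrate, so its plateau stands short of the end of that substrate. The two runs give s, the gain in E per power of ten of catalyst loading, as 0.773. A straight line in the logarithm of loading then puts the flask at 0.2 mol% at E = 1.05, which is 32.6% left-handed product. The right-handed product averages 0.429% over both runs. Held against that plateau, this average gives an excess of 97.4% and 33.0% reacted at 30 h, and the same excess is assumed for 3.0 h, taking the two products to grow in step. Friday's loading is twice this charge and adds 0.240 to E, so the charge stays at 0.2 mol%.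

The forecast gives 99%, 98.8% and 33%, holding that “the catalyst is dying rather than the substrate running out”, and its excess stands above this reckoning's.

The flask gives 96.7% at 3.0 h, 96.2% at 30 h and 34.0% reacted, while its free catalyst has fallen to 0.178% of the charge at 15.0 h, the rest standing as spent catalyst A, 68.6%, and spent catalyst B, 31.3%.

    gas ⇌ coupling partner, rate k1*(csat - [coupling partner]) (kL = 9.30 h⁻¹)
    free catalyst → spent catalyst B (k = 0.290 h⁻¹)
    2 free catalyst → spent catalyst A (k = 9200 L mol⁻¹ h⁻¹)
    coupling partner + free catalyst + left-handed substrate → free catalyst + left-handed product (k = 3.20 × 10⁶ L² mol⁻² h⁻¹)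
    coupling partner + free catalyst + right-handed substrate → free catalyst + right-handed product (k = 38000 L² mol⁻² h⁻¹)

Carrying the line of slope s below Saturday's loading to a neighbouring flask charged with 0.05 mol% gives E = 0.589, which leaves 55.5% of the left-handed substrate, and that neighbour ends with 53% of it left and 23.6% reacted.

(All runs stem from a simulated flask with made-up constants; noise was put on by code.)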